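The runs were generated by integration with made-up constants, noise included.

**Late readings.** Late in the two earlier runs, ash and cedar, free monomer falls ever more slowly. At 120 min it stands at 20.9% and 16.6% of the charge. The percentages differ, but the concentrations nearly agree: 0.293 M and 0.299 M. Their mean, 0.296 M, is a reading taken as the floor R, the concentration of free monomer toward which both runs level off; the field calls this the equilibrium monomer concentration.

| setting | ash | cedar | violet | amber |
|---|---|---|---|---|
| free monomer | 1.4 M | 1.8 M | 1.1 M | 1.5 M |
| initiator | 55 mM | 55 mM | 55 mM | 55 mM |
| remark | run made earlier | run made earlier |  |  |
| time |  |  | 3.0 h | 3.0 h |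

- ash (time / min: monomer in chains / %, free monomer / %): 10.0: 25.4, 74.8; 15.0: 34.6, 65.3; 25.0: 48.9, 51.8; 40.0: 61.9, 38.1; 50.0: 67.4, 32.2; 80.0: 75.8, 24.8; 120: 78.9, 20.9
- cedar (time / min: monomer in chains / %, free monomer / %): 10.0: 26.6, 73.3; 15.0: 36.7, 63.5; 25.0: 51.4, 48.0; 40.0: 65.7, 34.6; 50.0: 71.3, 28.6; 80.0: 80.2, 19.4; 120: 83.3, 16.6

(readings scatter by 0.3 percentage points)

- which of the two ends with the longer chains by the average number of monomer units in a chain (chains begun, living or dead) ("neither" if they lie within 10%) (violet / amber / neither)
- average number of monomer units in a chain (chains begun, living or dead) at the end, violet
- average number of monomer units in a chain (chains begun, living or dead) at the end, amber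

- the average divides the monomer in chains by the number of chains begun, living and dead together
- the numbers in the tables scatter by 0.3 percentage points (one standard deviation)
- the earlier runs do not show the number of chains; that part of a forecast is a guess

**Two extremes.** The asked time, 3.0 h, lies beyond the last reading, so both new flasks are taken at their end. Suppose each initiator begins one chain. With no floor, the whole charge enters chains, and the length is charge over initiator: 20.0 for violet, 27.3 for amber. With the floor, the length is (charge − R) over initiator: 14.6 for violet, 21.9 for amber. The real flasks lie between these extremes, and the levelling readings put them near the second. Any initiator that begins no chain raises the length above it, but the number of chains is a guess here. The reckoning committed to is the second pair.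

**The forecast.** The forecast names amber as longer, with 14.9 for violet and 22.2 for amber. These stand a little above the second pair: it saw the levels as “both still falling slightly” and took a floor of 0.28 M instead of R.

**The result.** Violet ends at 15.9 and amber at 23.3, so amber is longer, mainly because of the difference in the concentration of free monomer, and each lies above its lower extreme .

    free monomer + living end → monomer in chains + living end, rate k1*[living end]*[free monomer] (k = 0.0120 M⁻¹ s⁻¹)
    free monomer + initiator → living end + monomer in chains (k = 0.00940 M⁻¹ s⁻¹)
    monomer in chains + living end → free monomer + living end, rate k3*[living end] as long as [monomer in chains] is above zero (k = 0.00340 s⁻¹)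
    2 initiator → spent initiator (k = 0.0140 M⁻¹ s⁻¹)

The return of monomer in chains to free monomer is a part of the reason for the shortfall from the first extreme: with that path taken away, violet reaches 21.5. The floor also serves the flask like amber but charged with 0.38 M of free monomer. Its extremes are 1.53 and 6.91, and that flask ends at 2.13.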